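**Retrosynthetic overview**

1. The target is a (2S,3S)-3-aroyl-3-hydroxy-2-aryl-2,3-dihydrobenzofuran with a 2',4'-dihydroxychalcone arm at C5. The arm is cut at the aryl–vinyl bond (Heck), and all five phenols are carried as tert-butyldimethylsilyl (TBS) ethers.
2. Enabling feature: C3 is the carbinol carbon of an α-ketol (C3–OH next to the aroyl C=O), and its ring neighbour C2 is a benzylic carbon bound to O1. The ring-A bridge O1–C7a=C3a holds C2 δ to C3, so C3 is the retron of a diketone carbonyl and C2–C3 the retron of a 1,6-hydrogen transfer followed by biradical collapse.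
3. Key disconnection C2–C3: photocyclisation of an achiral 2-(benzyloxy)benzil should make the C–C bond, the tertiary alcohol, both stereocentres (relative) and the dihydrofuran ring in one operation. The enantiomers are then separated on a chiral phase.
4. The benzil comes from a diarylalkyne (KMnO4), the alkyne from a 2-iodoaryl benzyl ether and an arylacetylene (Sonogashira), and the ether from 4-bromo-2-iodophenol and a silyloxybenzyl alcohol (Mitsunobu).
5. Ring order: the four benzene rings are bought; the dihydrofuran ring (O1–C2–C3–C3a–C7a) is the only ring closed, and no ring is formed after it.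

Key step: step 6

TBS = tert-butyldimethylsilyl throughout.

Step 1
Reactants: 1 2,4-dihydroxybenzaldehyde
Product: 2 2,4-bis(TBS-oxy)benzaldehyde
Conditions: TBSCl (2.5 equiv), imidazole, DMF, 20 °C
Reagents that add atoms: tert-butyldimethylsilyl chloride, CC(C)(C)[Si](C)(C)Cl
Why: Imidazole-promoted O-silylation, with excess reagent because the 2-hydroxyl is hydrogen-bonded to the aldehyde; silyl ethers are chosen because they carry no hydrogen δ to the later aroyl carbonyl and are removed by fluoride at the end.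

Step 2
Reactants: 2 2,4-bis(TBS-oxy)benzaldehyde
Product: 3 1-ethynyl-2,4-bis(TBS-oxy)benzene
Conditions: Me3SiCHN2, lithium diisopropylamide, THF, −78 °C to 0 °C
Reagents that add atoms: (trimethylsilyl)diazomethane, C[Si](C)(C)C=[N+]=[N-]
Why: Colvin rearrangement: the lithiated silyldiazomethane adds to the aldehyde, Peterson-type loss of silanolate and then of N2 gives an alkylidene carbene whose 1,2-shift delivers the terminal alkyne, without the methoxide that would strip aryl silyl ethers.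

Step 3
Reactants: 4 4-bromo-2-iodophenol; 5 [4-(TBS-oxy)phenyl]methanol
Product: 6 4-bromo-2-iodo-1-{[4-(TBS-oxy)phenyl]methoxy}benzene
Conditions: PPh3, diisopropyl azodicarboxylate, THF, 0 °C to 20 °C
Reagents that add atoms: none
Why: Mitsunobu etherification of an acidic phenol with a primary benzylic alcohol under neutral conditions, which avoids the carbonate bases that cleave aryl silyl ethers.

Step 4
Reactants: 6 4-bromo-2-iodo-1-{[4-(TBS-oxy)phenyl]methoxy}benzene; 3 1-ethynyl-2,4-bis(TBS-oxy)benzene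
Product: 7 4-bromo-2-{[2,4-bis(TBS-oxy)phenyl]ethynyl}-1-{[4-(TBS-oxy)phenyl]methoxy}benzene
Conditions: PdCl2(PPh3)2 (2 mol%), CuI (4 mol%), Et3N, THF, 20 °C
Reagents that add atoms: none
Why: Sonogashira coupling; at room temperature oxidative addition into C–I is much faster than into C–Br, so the bromide should be kept for step 10.

Step 5
Reactants: 7 4-bromo-2-{[2,4-bis(TBS-oxy)phenyl]ethynyl}-1-{[4-(TBS-oxy)phenyl]methoxy}benzene
Product: 8 1-(5-bromo-2-{[4-(TBS-oxy)phenyl]methoxy}phenyl)-2-[2,4-bis(TBS-oxy)phenyl]ethane-1,2-dione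
Conditions: KMnO4, NaHCO3, MgSO4, acetone/H2O, 0 °C to 20 °C
Reagents that add atoms: potassium permanganate, [K+].[O-][Mn](=O)(=O)=O
Why: Permanganate oxidation of a diarylalkyne to the benzil through a cyclic manganate ester under buffered neutral conditions; a cycloaddition-type oxidant is chosen because π-acidic metal or iodonium oxidants would invite attack of the ortho ether oxygen on the activated alkyne and give a benzofuran.

Step 6
Reactants: 8 1-(5-bromo-2-{[4-(TBS-oxy)phenyl]methoxy}phenyl)-2-[2,4-bis(TBS-oxy)phenyl]ethane-1,2-dione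
Product: 10 rac-(2S*,3S*)-[5-bromo-3-hydroxy-2-[4-(TBS-oxy)phenyl]-2,3-dihydro-1-benzofuran-3-yl][2,4-bis(TBS-oxy)phenyl]methanone, via 1,5-biradical 9 (not isolated)
Conditions: hν (405 nm LEDs), degassed benzene (0.005 M), 20 °C
Reagents that add atoms: none
Why: Norrish–Yang photocyclisation: excitation of the n→π* band of the diketone and intersystem crossing should give a triplet whose ring-A-bound carbonyl oxygen abstracts one of the two benzylic, O1-bound hydrogens through a seven-membered transition state (1,6-hydrogen transfer), producing the 1,5-biradical 9 with a ketyl-type radical at C3 stabilised by the neighbouring aroyl group and an α-oxy benzylic radical at C2. After spin inversion the two radical centres combine, which forms C2–C3 and closes the dihydrofuran ring by 1,5-biradical recombination, a five-membered closure that is not subject to polar Baldwin constraints. The closest known reaction type is the photocyclisation of 2-(benzyloxy)phenyl ketones and 2-(benzyloxy)phenylglyoxylic esters to 2-aryl-3-hydroxy-2,3-dihydrobenzofurans. C2 and C3 are created together and their relative configuration should be fixed in the ring-closing transition state: in a non-hydrogen-bonding solvent the C3 hydroxyl is tied to the aroyl oxygen by an internal hydrogen bond, the aroyl group is then the bulky substituent, and the 2-aryl group takes the face anti to it (aryl cis to OH, the 2S*,3S* series); no absolute configuration is induced, so the racemate is expected. Site selectivity between the two carbonyl oxygens is needed: the proximal oxygen can reach the C–H bond in the plane of its n orbital with ring A still conjugated, whereas the distal oxygen would need an eight-membered array with ring A twisted out of plane, and the silyl ethers on the aroyl ring offer no δ-hydrogen. Chromophore selectivity is secured by 405 nm light, which only the yellow diketone absorbs, so the aryl ketone product should not be photolysed.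

Step 7
Reactants: 10 rac-(2S*,3S*)-[5-bromo-3-hydroxy-2-[4-(TBS-oxy)phenyl]-2,3-dihydro-1-benzofuran-3-yl][2,4-bis(TBS-oxy)phenyl]methanone
Product: 11 [(2S,3S)-5-bromo-3-hydroxy-2-[4-(TBS-oxy)phenyl]-2,3-dihydro-1-benzofuran-3-yl][2,4-bis(TBS-oxy)phenyl]methanone
Conditions: preparative supercritical-fluid chromatography, amylose tris(3,5-dimethylphenylcarbamate) stationary phase, CO2/i-PrOH, 35 °C
Reagents that add atoms: none
Why: Resolution by chromatography on a chiral stationary phase secures the absolute configuration; the bromine atom allows its assignment by anomalous-dispersion X-ray analysis, and neither centre can epimerise under these neutral conditions (C3 is quaternary, C2 is a non-acidic benzylic ether carbon).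

Step 8
Reactants: 2 2,4-bis(TBS-oxy)benzaldehyde
Product: 12 1-[2,4-bis(TBS-oxy)phenyl]prop-2-en-1-ol (racemic)
Conditions: CH2=CHMgBr, THF, −78 °C; AcOH quench at −78 °C
Reagents that add atoms: vinylmagnesium bromide, C=C[Mg]Br
Why: Grignard 1,2-addition to the aldehyde; the cold acidic quench should prevent migration of the ortho silyl group from the phenolic oxygen to the new alkoxide.

Step 9
Reactants: 12 1-[2,4-bis(TBS-oxy)phenyl]prop-2-en-1-ol
Product: 13 1-[2,4-bis(TBS-oxy)phenyl]prop-2-en-1-one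
Conditions: Dess–Martin periodinane, CH2Cl2, 0 °C to 20 °C; used at once
Reagents that add atoms: none
Why: Dess–Martin oxidation of an allylic benzylic alcohol under mild non-basic conditions; the polymerisable aryl vinyl ketone is not stored.

Step 10
Reactants: 11 [(2S,3S)-5-bromo-3-hydroxy-2-[4-(TBS-oxy)phenyl]-2,3-dihydro-1-benzofuran-3-yl][2,4-bis(TBS-oxy)phenyl]methanone; 13 1-[2,4-bis(TBS-oxy)phenyl]prop-2-en-1-one
Product: 14 (E)-3-[(2S,3S)-3-[2,4-bis(TBS-oxy)benzoyl]-3-hydroxy-2-[4-(TBS-oxy)phenyl]-2,3-dihydro-1-benzofuran-5-yl]-1-[2,4-bis(TBS-oxy)phenyl]prop-2-en-1-one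
Conditions: Pd2(dba)3 (2 mol%), [HP(t-Bu)3]BF4 (8 mol%), Cy2NMe, 1,4-dioxane, 60 °C
Reagents that add atoms: none
Why: Heck reaction: oxidative addition into the C5–Br bond, syn carbopalladation at the terminal carbon of the vinyl ketone and syn β-hydride elimination should give the E-enone, with the weak amine base leaving the tertiary α-ketol and both stereocentres untouched.

Step 11
Reactants: 14 (E)-3-[(2S,3S)-3-[2,4-bis(TBS-oxy)benzoyl]-3-hydroxy-2-[4-(TBS-oxy)phenyl]-2,3-dihydro-1-benzofuran-5-yl]-1-[2,4-bis(TBS-oxy)phenyl]prop-2-en-1-one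
Product: 15 (E)-3-[(2S,3S)-3-(2,4-dihydroxybenzoyl)-3-hydroxy-2-(4-hydroxyphenyl)-2,3-dihydro-1-benzofuran-5-yl]-1-(2,4-dihydroxyphenyl)prop-2-en-1-one
Conditions: Bu4NF (5.5 equiv), AcOH (5.5 equiv), THF, 0 °C
Reagents that add atoms: none
Why: Fluoride cleavage of five aryl silyl ethers, buffered with acetic acid so that the phenols are released near neutrality; this should avoid base-induced α-ketol rearrangement, opening at C2 through a para-quinone methide and chalcone-to-flavanone cyclisation.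

**Compound list**

1 | 2,4-dihydroxybenzaldehyde | O=Cc1ccc(O)cc1O | starting material
2 | 2,4-bis(TBS-oxy)benzaldehyde | O=Cc1ccc(O[Si](C)(C)C(C)(C)C)cc1O[Si](C)(C)C(C)(C)C | intermediate
3 | 1-ethynyl-2,4-bis(TBS-oxy)benzene | C#Cc1ccc(O[Si](C)(C)C(C)(C)C)cc1O[Si](C)(C)C(C)(C)C | intermediate
4 | 4-bromo-2-iodophenol | Oc1ccc(Br)cc1I | starting material
5 | [4-(TBS-oxy)phenyl]methanol | OCc1ccc(O[Si](C)(C)C(C)(C)C)cc1 | starting material
6 | 4-bromo-2-iodo-1-{[4-(TBS-oxy)phenyl]methoxy}benzene | Brc1ccc(OCc2ccc(O[Si](C)(C)C(C)(C)C)cc2)c(I)c1 | intermediate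
7 | 4-bromo-2-{[2,4-bis(TBS-oxy)phenyl]ethynyl}-1-{[4-(TBS-oxy)phenyl]methoxy}benzene | Brc1ccc(OCc2ccc(O[Si](C)(C)C(C)(C)C)cc2)c(C#Cc2ccc(O[Si](C)(C)C(C)(C)C)cc2O[Si](C)(C)C(C)(C)C)c1 | intermediate
8 | 1-(5-bromo-2-{[4-(TBS-oxy)phenyl]methoxy}phenyl)-2-[2,4-bis(TBS-oxy)phenyl]ethane-1,2-dione | Brc1ccc(OCc2ccc(O[Si](C)(C)C(C)(C)C)cc2)c(C(=O)C(=O)c2ccc(O[Si](C)(C)C(C)(C)C)cc2O[Si](C)(C)C(C)(C)C)c1 | intermediate
9 | 1,5-biradical formed from 8 by transfer of a benzylic hydrogen to the ring-A-bound carbonyl oxygen (radical centres at the hydroxy-bearing carbon and at the OCH carbon) | Brc1ccc(O[CH]c2ccc(O[Si](C)(C)C(C)(C)C)cc2)c([C](O)C(=O)c2ccc(O[Si](C)(C)C(C)(C)C)cc2O[Si](C)(C)C(C)(C)C)c1 | intermediate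
10 | rac-(2S*,3S*)-[5-bromo-3-hydroxy-2-[4-(TBS-oxy)phenyl]-2,3-dihydro-1-benzofuran-3-yl][2,4-bis(TBS-oxy)phenyl]methanone (2-aryl cis to 3-OH; both enantiomers) | Brc1ccc2c(c1)[C@@](O)(C(=O)c1ccc(O[Si](C)(C)C(C)(C)C)cc1O[Si](C)(C)C(C)(C)C)[C@H](c1ccc(O[Si](C)(C)C(C)(C)C)cc1)O2.Brc1ccc2c(c1)[C@](O)(C(=O)c1ccc(O[Si](C)(C)C(C)(C)C)cc1O[Si](C)(C)C(C)(C)C)[C@@H](c1ccc(O[Si](C)(C)C(C)(C)C)cc1)O2 | intermediate
11 | [(2S,3S)-5-bromo-3-hydroxy-2-[4-(TBS-oxy)phenyl]-2,3-dihydro-1-benzofuran-3-yl][2,4-bis(TBS-oxy)phenyl]methanone | Brc1ccc2c(c1)[C@@](O)(C(=O)c1ccc(O[Si](C)(C)C(C)(C)C)cc1O[Si](C)(C)C(C)(C)C)[C@H](c1ccc(O[Si](C)(C)C(C)(C)C)cc1)O2 | intermediate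
12 | 1-[2,4-bis(TBS-oxy)phenyl]prop-2-en-1-ol (racemic; the carbinol centre is removed in step 9) | C=CC(O)c1ccc(O[Si](C)(C)C(C)(C)C)cc1O[Si](C)(C)C(C)(C)C | intermediate
13 | 1-[2,4-bis(TBS-oxy)phenyl]prop-2-en-1-one | C=CC(=O)c1ccc(O[Si](C)(C)C(C)(C)C)cc1O[Si](C)(C)C(C)(C)C | intermediate
14 | (E)-3-[(2S,3S)-3-[2,4-bis(TBS-oxy)benzoyl]-3-hydroxy-2-[4-(TBS-oxy)phenyl]-2,3-dihydro-1-benzofuran-5-yl]-1-[2,4-bis(TBS-oxy)phenyl]prop-2-en-1-one | O=C(/C=C/c1ccc2c(c1)[C@@](O)(C(=O)c1ccc(O[Si](C)(C)C(C)(C)C)cc1O[Si](C)(C)C(C)(C)C)[C@H](c1ccc(O[Si](C)(C)C(C)(C)C)cc1)O2)c1ccc(O[Si](C)(C)C(C)(C)C)cc1O[Si](C)(C)C(C)(C)C | intermediate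
15 | (E)-3-[(2S,3S)-3-(2,4-dihydroxybenzoyl)-3-hydroxy-2-(4-hydroxyphenyl)-2,3-dihydro-1-benzofuran-5-yl]-1-(2,4-dihydroxyphenyl)prop-2-en-1-one | O=C(/C=C/c1ccc2c(c1)[C@@](O)(C(=O)c1ccc(O)cc1O)[C@H](c1ccc(O)cc1)O2)c1ccc(O)cc1O | target

**Step count**

Total: 11 steps. Longest linear sequence: 8 steps (steps 1, 2, 4, 5, 6, 7, 10, 11, from 2,4-dihydroxybenzaldehyde).

**Steps most likely to fail**

Step 6. The hydrogen may instead be taken by the distal carbonyl oxygen, with closure at the distal carbon to a six-membered ketol, or the biradical may collapse with poor facial discrimination. The fallback sets out from 6 and comes back to the route at 10; it goes through an α-keto ester, in which only the ring-A ketone can abstract a hydrogen. The Grignard reagent {5-bromo-2-[(4-TBS-oxyphenyl)methoxy]phenyl}magnesium chloride F1 should form from 6 by iodine–magnesium exchange with i-PrMgCl·LiCl (THF, −40 °C, C–Br retained). F1 is added to excess dimethyl oxalate at −78 °C, which should give the keto ester methyl (5-bromo-2-{[4-(TBS-oxy)phenyl]methoxy}phenyl)(oxo)acetate F2 by mono-addition. F2 is irradiated (365 nm, benzene, 20 °C), the photocyclisation known for 2-(benzyloxy)phenylglyoxylates, and the hydroxy ester rac-methyl (2S*,3S*)-5-bromo-3-hydroxy-2-[4-(TBS-oxy)phenyl]-2,3-dihydro-1-benzofuran-3-carboxylate F3 is expected. F3 is treated with MeNHOMe·HCl and i-PrMgCl (THF, −20 °C), which should give the Weinreb amide rac-(2S*,3S*)-5-bromo-3-hydroxy-N-methoxy-N-methyl-2-[4-(TBS-oxy)phenyl]-2,3-dihydro-1-benzofuran-3-carboxamide F4 without touching C2 or C3. Separately, commercial 4-bromoresorcinol is silylated (TBSCl, imidazole, DMF), and the aryl bromide 1-bromo-2,4-bis(TBS-oxy)benzene F5 should result. F5 undergoes bromine–lithium exchange (n-BuLi, THF, −78 °C), and the aryllithium [2,4-bis(TBS-oxy)phenyl]lithium F6 is used at once at −78 °C, before the ortho silyl group can migrate from oxygen to carbon. F6 is added to F4, whose hydroxyl has first been deprotonated with one equivalent of i-PrMgCl, and the ketone 10 should result after aqueous work-up.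

Step 5. Over-oxidation may cleave the central C–C bond to the two benzoic acids, or the benzylic ether methylene may be oxidised. The fallback sets out from 7 and comes back to the route at 8. The (Z)-stilbene 4-bromo-2-{(Z)-2-[2,4-bis(TBS-oxy)phenyl]ethenyl}-1-{[4-(TBS-oxy)phenyl]methoxy}benzene F7 should form from 7 by semi-hydrogenation (H2, Pd/CaCO3 poisoned with Pb(OAc)2, quinoline, EtOAc, 20 °C). F7 is dihydroxylated (OsO4 cat., N-methylmorpholine N-oxide, acetone/H2O, 20 °C), and the racemic syn-diol 1-(5-bromo-2-{[4-(TBS-oxy)phenyl]methoxy}phenyl)-2-[2,4-bis(TBS-oxy)phenyl]ethane-1,2-diol F8 is expected. F8 is oxidised at both carbinol carbons under activated-DMSO conditions (DMSO, (CF3CO)2O, then Et3N, CH2Cl2, −78 °C), which do not cleave the glycol C–C bond, and the benzil 8 should result.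

Step 10. The vinyl ketone may polymerise faster than palladium inserts into the electron-rich C–Br bond. The fallback sets out from 11 and comes back to the route at 14. The styrene [(2S,3S)-5-ethenyl-3-hydroxy-2-[4-(TBS-oxy)phenyl]-2,3-dihydro-1-benzofuran-3-yl][2,4-bis(TBS-oxy)phenyl]methanone F9 should form from 11 by Stille coupling with tributyl(vinyl)stannane (Pd(PPh3)4, toluene, 100 °C). F9 is then joined to 13 by olefin cross-metathesis (second-generation Hoveyda–Grubbs catalyst, CH2Cl2, 40 °C), which should give the E-enone 14.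

**Further compounds**

F1 | step 6 | {5-bromo-2-[(4-TBS-oxyphenyl)methoxy]phenyl}magnesium chloride | Cl[Mg]c1cc(Br)ccc1OCc1ccc(O[Si](C)(C)C(C)(C)C)cc1
F2 | step 6 | methyl (5-bromo-2-{[4-(TBS-oxy)phenyl]methoxy}phenyl)(oxo)acetate | COC(=O)C(=O)c1cc(Br)ccc1OCc1ccc(O[Si](C)(C)C(C)(C)C)cc1
F3 | step 6 | rac-methyl (2S*,3S*)-5-bromo-3-hydroxy-2-[4-(TBS-oxy)phenyl]-2,3-dihydro-1-benzofuran-3-carboxylate | Brc1ccc2c(c1)[C@@](O)(C(=O)OC)[C@H](c1ccc(O[Si](C)(C)C(C)(C)C)cc1)O2.Brc1ccc2c(c1)[C@](O)(C(=O)OC)[C@@H](c1ccc(O[Si](C)(C)C(C)(C)C)cc1)O2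
F4 | step 6 | rac-(2S*,3S*)-5-bromo-3-hydroxy-N-methoxy-N-methyl-2-[4-(TBS-oxy)phenyl]-2,3-dihydro-1-benzofuran-3-carboxamide | Brc1ccc2c(c1)[C@@](O)(C(=O)N(C)OC)[C@H](c1ccc(O[Si](C)(C)C(C)(C)C)cc1)O2.Brc1ccc2c(c1)[C@](O)(C(=O)N(C)OC)[C@@H](c1ccc(O[Si](C)(C)C(C)(C)C)cc1)O2
F5 | step 6 | 1-bromo-2,4-bis(TBS-oxy)benzene | Brc1ccc(O[Si](C)(C)C(C)(C)C)cc1O[Si](C)(C)C(C)(C)C
F6 | step 6 | [2,4-bis(TBS-oxy)phenyl]lithium | [Li]c1ccc(O[Si](C)(C)C(C)(C)C)cc1O[Si](C)(C)C(C)(C)C
F7 | step 5 | 4-bromo-2-{(Z)-2-[2,4-bis(TBS-oxy)phenyl]ethenyl}-1-{[4-(TBS-oxy)phenyl]methoxy}benzene | Brc1ccc(OCc2ccc(O[Si](C)(C)C(C)(C)C)cc2)c(/C=C\c2ccc(O[Si](C)(C)C(C)(C)C)cc2O[Si](C)(C)C(C)(C)C)c1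
F8 | step 5 | 1-(5-bromo-2-{[4-(TBS-oxy)phenyl]methoxy}phenyl)-2-[2,4-bis(TBS-oxy)phenyl]ethane-1,2-diol (racemic syn-diol; both centres are removed on oxidation) | Brc1ccc(OCc2ccc(O[Si](C)(C)C(C)(C)C)cc2)c(C(O)C(O)c2ccc(O[Si](C)(C)C(C)(C)C)cc2O[Si](C)(C)C(C)(C)C)c1
F9 | step 10 | [(2S,3S)-5-ethenyl-3-hydroxy-2-[4-(TBS-oxy)phenyl]-2,3-dihydro-1-benzofuran-3-yl][2,4-bis(TBS-oxy)phenyl]methanone | C=Cc1ccc2c(c1)[C@@](O)(C(=O)c1ccc(O[Si](C)(C)C(C)(C)C)cc1O[Si](C)(C)C(C)(C)C)[C@H](c1ccc(O[Si](C)(C)C(C)(C)C)cc1)O2
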